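Everything rests on cutting the seven-membered ring (ring F) between C9, the methine carrying the pendant catechol ring D, and the fused catechol ring B. C9 is flanked by two para-oxygenated arenes, so it can enter as a ketone carbonyl: in one operation acid closes ring F by cyclodehydration onto ring B, and triethylsilane then reduces the doubly benzylic C9 cation from the convex face fixed by C8 (the methine shared by the six- and seven-membered rings) and the rigid dihydrophenanthrene. The precursor is an enantioenriched 10-aryl-9,10-dihydrophenanthrene with a 2-aryl-2-oxoethyl arm, obtained by chiral-acid hydroarylation of a biaryl hydroxystilbene.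

Key step: step 7

Labels (target): ring A = resorcinol ring; ring C = the mono-oxygenated ring bonded to ring A; ring E = the six-membered ring of the 9,10-dihydrophenanthrene built from A and C, containing C7 (CH2, on ring A) and C8 (CH, on ring C); ring B = catechol ring fused to the seven-membered ring F; ring D = pendant catechol ring; C9 = CH of ring F bearing ring D; C10 = CH2 of ring F, on ring C. Ring carbons: a4–c5 is the biaryl bond, a5 bears C7, c6 bears C8, c1 bears C10, c3 bears the ring-C oxygen (para to c6); b1 bears C8, b6 bears C9, b3 and b4 bear oxygen (b3 para to b6, b4 para to b1). The target is 8R,9S, with H8 and H9 cis on ring F.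

Assumption: the sense of induction of the chiral acid in step 6 cannot be predicted with certainty; the catalyst antipode that gives R at C8 is used.

Step 1
Reactants: 1 3,4-dimethoxyacetophenone; 2 1,3-dibromo-5-methoxybenzene (3 equiv)
Product: 3 2-(3-bromo-5-methoxyphenyl)-1-(3,4-dimethoxyphenyl)ethan-1-one
Conditions: Pd2(dba)3 (1.5 mol%), Xantphos (3.6 mol%), NaOtBu (1.3 equiv), THF, 70 °C
Reagents that add atoms: none
Why: Pd-catalysed ketone α-arylation (Buchwald–Hartwig type); the excess of symmetrical dibromide should limit reaction to one C–Br bond, and Xantphos favours mono-arylation of the methyl ketone.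

Step 2
Reactants: 3 2-(3-bromo-5-methoxyphenyl)-1-(3,4-dimethoxyphenyl)ethan-1-one
Product: 4 1-(3,4-dimethoxyphenyl)-2-[3-methoxy-5-(pinacolboryl)phenyl]ethan-1-one
Conditions: B2pin2 (1.2 equiv), Pd(dppf)Cl2 (3 mol%), KOAc (3 equiv), 1,4-dioxane, 90 °C
Reagents that add atoms: bis(pinacolato)diboron, CC1(C)OB(OC1(C)C)B1OC(C)(C)C(C)(C)O1
Why: Miyaura borylation; KOAc is too weak a base to trigger enolate arylation or aldol chemistry of the deoxybenzoin.

Step 3
Reactants: 5 4-hydroxy-3-methoxybenzyl alcohol (vanillyl alcohol)
Product: 6 (4-hydroxy-3-methoxybenzyl)triphenylphosphonium bromide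
Conditions: PPh3·HBr (1.05 equiv), MeCN, reflux
Reagents that add atoms: triphenylphosphine hydrobromide, [Br-].[PH+](c1ccccc1)(c1ccccc1)c1ccccc1
Why: acid-promoted substitution of the p-hydroxybenzylic alcohol (through its quinone methide or benzylic cation) by triphenylphosphine should give the phosphonium salt directly.

Step 4
Reactants: 6 (4-hydroxy-3-methoxybenzyl)triphenylphosphonium bromide; 7 2-bromo-3,5-dimethoxybenzaldehyde
Product: 8 4-[(E)-2-(2-bromo-3,5-dimethoxyphenyl)ethenyl]-2-methoxyphenol
Conditions: KOtBu (2.2 equiv), THF, 0 °C to rt; then (PhS)2 (5 mol%), THF, reflux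
Reagents that add atoms: none
Why: Wittig olefination by the phenoxide ylide (two equivalents of base), followed by thiyl-radical Z-to-E isomerisation; the alkene geometry is in any case erased in step 6.

Step 5
Reactants: 8 4-[(E)-2-(2-bromo-3,5-dimethoxyphenyl)ethenyl]-2-methoxyphenol; 4 the pinacol boronate
Product: 9 1-(3,4-dimethoxyphenyl)-2-{2'-[(E)-2-(4-hydroxy-3-methoxyphenyl)ethenyl]-4',5,6'-trimethoxy-[1,1'-biphenyl]-3-yl}ethan-1-one
Conditions: Pd(OAc)2 (5 mol%), SPhos (10 mol%), K3PO4 (3 equiv), toluene/H2O 10:1, 90 °C
Reagents that add atoms: none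
Why: Suzuki–Miyaura coupling; SPhos–Pd is suited to the di-ortho-substituted bromide, and under aqueous phosphate transmetalation should outrun enolate arylation.

Step 6
Reactants: 9 the biaryl hydroxystilbene ketone
Product: 10 2-[(10R)-10-(4-hydroxy-3-methoxyphenyl)-3,5,7-trimethoxy-9,10-dihydrophenanthren-1-yl]-1-(3,4-dimethoxyphenyl)ethan-1-one
Conditions: BINOL-derived N-triflyl phosphoramide (TRIP type, 10 mol%, the antipode that gives R at C8), PhCF3, 5 Å MS, 40 °C
Reagents that add atoms: none
Why: chiral Brønsted acid-catalysed intramolecular Friedel–Crafts hydroarylation: protonation at C7 gives the ring-B p-quinone methide (hydroxybenzyl cation) at C8 paired with the chiral anion, and ring C attacks through c6 (para to its methoxy group) in a 6-endo closure of ring E, the catalyst choosing the face that gives R at C8 while E and Z alkene converge.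

Step 7
Reactants: 10 the (10R)-dihydrophenanthrene ketone
Product: 13 (8R,9S)-cyclised hexamethyl ether phenol, via tertiary carbinol 11 (not isolated), via ring-F alkene 12 (not isolated)
Conditions: TfOH (2 equiv), HFIP/CH2Cl2 1:4, 0 °C to rt; then Et3SiH (4 equiv), −20 to 0 °C
Reagents that add atoms: none
Why: TfOH protonates the aryl ketone and ring-B carbon b6 (para to the b3 methoxy group) attacks the carbonyl carbon C9 in a 7-exo-trig Friedel–Crafts hydroxyalkylation that closes ring F, the only ring formed here; carbinol 11 ionises and rests as alkene 12, and once Et3SiH is added reprotonation at C10 regenerates the planar, doubly benzylic C9 cation, which takes up hydride. The closest known reaction types are the Bradsher-type cyclodehydration of aryl ketones onto arenes and the ionic hydrogenation of 1,1-diarylalkenes with silane and acid. The step is stereoconvergent, since both C9 epimers of 11 and alkene 12 funnel through the same cation, so only the face of hydride delivery matters. That face is set by C8: ring E holds C7 pseudo-equatorial on the boat-shaped ring F, so H8 is pseudo-axial on the convex face while rings B and C wall off the concave face, and silane should attack C9 from the convex face, placing H9 cis to H8 and ring D on the concave side (9S). Regioselectivity for b6 over the hindered b2 follows from para-methoxy activation, and cyclisation before carbonyl reduction is secured by adding the silane only after the ketone is consumed. C8 carries no leaving group and should stay R.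

Step 8
Reactants: 13 the (8R,9S)-cyclised hexamethyl ether phenol
Product: 14 CNP0306974.1, the (8R,9S)-heptaphenol
Conditions: BBr3 (12 equiv), CH2Cl2, −78 °C to rt; then H2O, 0 °C
Reagents that add atoms: none
Why: BBr3 cleavage of all six aryl methyl ethers; no bond to C8 or C9 is broken, so both stereocentres should be retained.

Compound list
1 | 3,4-dimethoxyacetophenone | CC(=O)c1ccc(OC)c(OC)c1 | starting material
2 | 1,3-dibromo-5-methoxybenzene | COc1cc(Br)cc(Br)c1 | starting material
3 | 2-(3-bromo-5-methoxyphenyl)-1-(3,4-dimethoxyphenyl)ethan-1-one | COc1cc(Br)cc(CC(=O)c2ccc(OC)c(OC)c2)c1 | intermediate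
4 | 1-(3,4-dimethoxyphenyl)-2-[3-methoxy-5-(4,4,5,5-tetramethyl-1,3,2-dioxaborolan-2-yl)phenyl]ethan-1-one | COc1cc(B2OC(C)(C)C(C)(C)O2)cc(CC(=O)c2ccc(OC)c(OC)c2)c1 | intermediate
5 | 4-hydroxy-3-methoxybenzyl alcohol (vanillyl alcohol) | COc1cc(CO)ccc1O | starting material
6 | (4-hydroxy-3-methoxybenzyl)triphenylphosphonium bromide | COc1cc(C[P+](c2ccccc2)(c2ccccc2)c2ccccc2)ccc1O.[Br-] | intermediate
7 | 2-bromo-3,5-dimethoxybenzaldehyde | COc1cc(C=O)c(Br)c(OC)c1 | starting material
8 | 4-[(E)-2-(2-bromo-3,5-dimethoxyphenyl)ethenyl]-2-methoxyphenol | COc1cc(OC)c(Br)c(/C=C/c2ccc(O)c(OC)c2)c1 | intermediate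
9 | 1-(3,4-dimethoxyphenyl)-2-{2'-[(E)-2-(4-hydroxy-3-methoxyphenyl)ethenyl]-4',5,6'-trimethoxy-[1,1'-biphenyl]-3-yl}ethan-1-one | COc1cc(CC(=O)c2ccc(OC)c(OC)c2)cc(c1)-c1c(OC)cc(OC)cc1/C=C/c1ccc(O)c(OC)c1 | intermediate
10 | 2-[(10R)-10-(4-hydroxy-3-methoxyphenyl)-3,5,7-trimethoxy-9,10-dihydrophenanthren-1-yl]-1-(3,4-dimethoxyphenyl)ethan-1-one | COc1cc(OC)c2c(c1)C[C@H](c1ccc(O)c(OC)c1)c1c(CC(=O)c3ccc(OC)c(OC)c3)cc(OC)cc1-2 | intermediate
11 | tertiary carbinol: ring F closed, C9 bearing OH and the 3,4-dimethoxyphenyl group (both C9 epimers), C8 R, methyl ethers as in 13 | COc1cc(OC)c2c(c1)C[C@@H]1c3cc(OC)c(O)cc3C(O)(c3ccc(OC)c(OC)c3)Cc3cc(OC)cc-2c31 | intermediate (not isolated)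
12 | ring-F alkene: C9=C10 double bond with the 3,4-dimethoxyphenyl group on C9, C8 R, methyl ethers as in 13 | COc1cc(OC)c2c(c1)C[C@@H]1c3cc(OC)c(O)cc3C(c3ccc(OC)c(OC)c3)=Cc3cc(OC)cc-2c31 | intermediate (not isolated)
13 | (8R,9S)-cyclised hexamethyl ether phenol: the target skeleton with OMe on both ring-A oxygens, the ring-C oxygen, both ring-D oxygens and b3 of ring B; free OH at b4 | COc1cc(OC)c2c(c1)C[C@@H]1c3cc(OC)c(O)cc3[C@H](c3ccc(OC)c(OC)c3)Cc3cc(OC)cc-2c31 | intermediate
14 | CNP0306974.1, (8R,9S)-heptaphenol | Oc1cc(O)c2c(c1)C[C@@H]1c3cc(O)c(O)cc3[C@H](c3ccc(O)c(O)c3)Cc3cc(O)cc-2c31 | target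

Total step count: 8. Longest linear sequence: 6 steps (steps 1, 2, 5, 6, 7, 8; the branch through steps 3 and 4 is equally long).

Steps most likely to fail

Step 7. The protonated, electron-rich aryl ketone may be too weak an electrophile for seven-membered ring closure, so that the carbonyl is simply reduced once silane is added. Hydride delivery to the C9 cation may also show too little facial bias, and a transannular hydride shift from C8 could erode that centre. The fallback sets out from 10 and changes the stereo-determining event. NaBH4 in MeOH at 0 °C should reduce the ketone to the secondary benzylic alcohol F1 (both carbinol epimers). BF3·OEt2 or TFA in CH2Cl2 at −40 to 0 °C then ionises F1 to the p-methoxybenzylic C9 cation, which ring B should trap at b6 in a direct Friedel–Crafts cycloalkylation. Here C9 already carries its hydrogen and its configuration is decided in the C–C bond-forming event (kinetically, or by equilibration, since such benzhydryl-type alkylations are reversible). The route is rejoined at 13.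

Step 6. Protonation of the stilbene by the chiral acid may be slow, discrimination of the two faces of the C8 cation in the ion pair may be insufficient, and closure at c4 (ortho to the methoxy group) may compete with closure at c6. The fallback sets out from 9 and replaces asymmetric catalysis by resolution. TfOH (10 mol%) in HFIP at 0 °C should give the racemic dihydrophenanthrene F2, which is resolved by preparative chiral SFC on a polysaccharide phase. The R enantiomer is 10, where the route is rejoined.

Step 5. Oxidative addition into the di-ortho-substituted bromide may be slow enough for protodeboronation of 4 and Pd-enolate arylation at the deoxybenzoin CH2 to take over. The fallback sets out from 8 and installs the ketone arm after the biaryl bond. Suzuki coupling of 8 with (3-chloro-5-methoxyphenyl)boronic acid (Pd(PPh3)4, Na2CO3, DME/H2O, 85 °C, C–Br over C–Cl) should give 4-[(E)-2-(3'-chloro-4,5',6-trimethoxy-[1,1'-biphenyl]-2-yl)ethenyl]-2-methoxyphenol F3. Pd/XPhos-catalysed α-arylation of ketone 1 with the aryl chloride of F3 (NaOtBu, 2.3 equiv, toluene, 80 °C) then gives 9, where the route is rejoined.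

Further compounds
F1 | step 7 | 2-[(10R)-10-(4-hydroxy-3-methoxyphenyl)-3,5,7-trimethoxy-9,10-dihydrophenanthren-1-yl]-1-(3,4-dimethoxyphenyl)ethan-1-ol (both carbinol epimers) | COc1cc(OC)c2c(c1)C[C@H](c1ccc(O)c(OC)c1)c1c(CC(O)c3ccc(OC)c(OC)c3)cc(OC)cc1-2
F2 | step 6 | racemic 2-[10-(4-hydroxy-3-methoxyphenyl)-3,5,7-trimethoxy-9,10-dihydrophenanthren-1-yl]-1-(3,4-dimethoxyphenyl)ethan-1-one | COc1cc(OC)c2c(c1)CC(c1ccc(O)c(OC)c1)c1c(CC(=O)c3ccc(OC)c(OC)c3)cc(OC)cc1-2
F3 | step 5 | 4-[(E)-2-(3'-chloro-4,5',6-trimethoxy-[1,1'-biphenyl]-2-yl)ethenyl]-2-methoxyphenol | COc1cc(Cl)cc(c1)-c1c(OC)cc(OC)cc1/C=C/c1ccc(O)c(OC)c1
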